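**Retrosynthetic overview**

1. Endgame: 19 ⇐ 18 (benzoylation of O6) ⇐ 17 (C6–OH-directed epoxidation of C8=C9) ⇐ 14 (reductive 1,3-transposition: C9 carbinol + C8=C14 methylene → CH3-14 and C8=C9) ⇐ 13 (isopropyl addition to the C4 ketone).
2. Key disconnection: ring B (cycloheptane C1, C5–C10) of 13 is cut at C5–C6 and at C8–C9 in one operation, giving the ring A bromo keto aldehyde 8 and the four-carbon iodoalkenyl aldehyde 11 (C6, C7, C8, C14).
3. Enabling feature: in ring B the C6 oxygen is β to the C4 oxygen of ring A (aldol retron, C5 is the enolate carbon of a C4 ketone), and C9 can be an allylic carbinol beside an exocyclic C8=C14 methylene (alkenylmetal + aldehyde retron). Both bonds are carbonyl additions that one reductant (CrCl2) can drive, and the C6–C7–C8 unit bridges them.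
4. 8 ⇐ enol silane 6 ⇐ enone 4 (asymmetric conjugate methylation sets the quaternary C1) ⇐ 3-ethoxycyclopentenone 1 + Grignard reagent 2.
5. Ring order: ring A (cyclopentane, from 1) → ring B (cycloheptane, step 7) → oxirane (step 10).

Key step: step 7

Remark on the chemistry: daucane numbering is used throughout (C1 quaternary ring-fusion carbon with CH3-15; C4 carbinol carbon with the isopropyl group; C5 ring-fusion CH; C6 benzoyloxy carbon; C8 oxirane carbon with CH3-14; C9 oxirane CH; ring A = C1–C5, ring B = C1, C5–C10). The goal is the drawn enantiomer, (1R,4R,5S,6S,8R,9S). C9 of 12–16 and the bromine-bearing carbon of 7 and 8 are epimer mixtures and are written without descriptor.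

**Route**

Step 1
Reactants: 1 3-ethoxycyclopent-2-en-1-one; 2 (1,3-dioxolan-2-ylmethyl)magnesium bromide
Product: 4 3-(1,3-dioxolan-2-ylmethyl)cyclopent-2-en-1-one, via tertiary carbinol adduct 3 (not isolated)
Conditions: THF, 0 → 23 °C; then 1 M HCl, 0 °C, 15 min
Reagents that add atoms: none
Why: Stork–Danheiser enone synthesis, in which 1,2-addition of the Grignard reagent to the vinylogous ester and acid-induced hydrolysis/dehydration of the adduct give the transposed 3-substituted enone while the dioxolane should survive brief cold dilute acid; no stereocenter is formed.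

Step 2
Reactants: 4 3-(1,3-dioxolan-2-ylmethyl)cyclopent-2-en-1-one
Product: 6 trimethyl{[(3R)-3-(1,3-dioxolan-2-ylmethyl)-3-methylcyclopent-1-en-1-yl]oxy}silane, via dimethylaluminium enolate 5 (not isolated)
Conditions: Me3Al, Cu(OTf)2 (5 mol %), chiral sulfonate-bearing N-heterocyclic carbene ligand (5 mol %, the enantiomer that gives 1R), THF, −78 °C; then Me3SiOTf, −78 → 0 °C
Reagents that add atoms: trimethylaluminium C[Al](C)C; trimethylsilyl trifluoromethanesulfonate C[Si](C)(C)OS(=O)(=O)C(F)(F)F
Why: Copper-catalysed asymmetric conjugate addition of Me3Al to a β-substituted cyclopentenone, in which the chiral carbene–copper catalyst delivers CH3 to one enone face and so sets the quaternary C1 (R), and O-silylation of the aluminium enolate fixes the enol double bond regiospecifically toward C5.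

Step 3
Reactants: 6 trimethyl{[(3R)-3-(1,3-dioxolan-2-ylmethyl)-3-methylcyclopent-1-en-1-yl]oxy}silane
Product: 7 (3R)-2-bromo-3-(1,3-dioxolan-2-ylmethyl)-3-methylcyclopentan-1-one (both C2 epimers)
Conditions: NBS, NaHCO3, THF, −78 → 0 °C
Reagents that add atoms: N-bromosuccinimide O=C1CCC(=O)N1Br
Why: Electrophilic bromination of a silyl enol ether places bromine only on the enol carbon C5 (regiospecific α-bromination), and the configuration at that carbon is irrelevant because it is erased in step 7.

Step 4
Reactants: 7 (3R)-2-bromo-3-(1,3-dioxolan-2-ylmethyl)-3-methylcyclopentan-1-one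
Product: 8 2-[(1R)-2-bromo-1-methyl-3-oxocyclopentyl]acetaldehyde (both C2 epimers)
Conditions: 1 M HCl, THF, 23 °C; used without storage
Reagents that add atoms: water O
Why: Acid-catalysed acetal hydrolysis unmasks the C9 aldehyde, and the α-bromo ketone is stable to aqueous acid.

Step 5
Reactants: 9 but-3-yn-1-ol
Product: 10 3-iodobut-3-en-1-ol
Conditions: NaI, Me3SiCl, H2O, MeCN, 23 °C
Reagents that add atoms: sodium iodide [Na+].[I-]
Why: Markovnikov hydroiodination of the terminal alkyne by HI generated in situ should give the 2-iodo-1-alkene.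

Step 6
Reactants: 10 3-iodobut-3-en-1-ol
Product: 11 3-iodobut-3-enal
Conditions: Dess–Martin periodinane, NaHCO3, CH2Cl2, 0 °C; used at once
Reagents that add atoms: none
Why: Dess–Martin oxidation under buffered neutral conditions should give the β,γ-unsaturated aldehyde without migration of the double bond into conjugation.

Step 7
Reactants: 8 2-[(1R)-2-bromo-1-methyl-3-oxocyclopentyl]acetaldehyde; 11 3-iodobut-3-enal
Product: 13 trans-fused keto diol (1R,5S,6S)-6,9-dihydroxy-11,12,13-trinordauc-8(14)-en-4-one (both C9 epimers), via aldol adduct 12 (not isolated)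
Conditions: CrCl2 (nickel-free, 8 equiv), 11 (2 equiv), THF/DMF, 0 °C, 8 added over 4 h; then DMF to 0.003 M, NiCl2 (2 mol %), 23 °C; aqueous NH4Cl
Reagents that add atoms: none
Why: CrCl2 reduces the C5–Br bond of 8 to an enolate of trivalent chromium fixed at C5, which adds to the aldehyde of 11 through a closed chair transition state to form C5–C6; after NiCl2 is added, zerovalent nickel inserts into the C8–I bond, transmetalation gives an alkenyl species of trivalent chromium, and this adds to the C9 aldehyde to form C8–C9. The closest known reaction types are the chromium Reformatsky aldol of α-bromo ketones with aldehydes and the Nozaki–Hiyama–Kishi cyclisation of iodoalkenyl aldehydes to medium-ring allylic alcohols, run here one after the other in the same flask with the same reductant. Ring B is closed in the second event as a 7-exo-trig addition of the C8 alkenylchromium to the C9 carbonyl. C5 is set by approach of the aldehyde to the enolate face anti to the larger 2-oxoethyl arm on C1 (C6 ends cis to CH3-15, which gives the trans ring fusion), C6 by the chair transition state of the ring-locked (E)-enolate (anti aldol, 5S,6S), and C9 is left uncontrolled because it becomes sp2 in step 9. The step needs cross- rather than self-addition and aldehyde-over-ketone chemoselectivity: slow addition of 8 to an excess of the less hindered aldehyde 11 with nickel absent (the iodoalkene is inert to CrCl2 alone) should secure the first, high dilution in the nickel stage favours ring closure, and organochromium reagents do not add to the C4 ketone.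

Step 8
Reactants: 13 trans-fused keto diol
Product: 14 (1R,4R,5S,6S)-dauc-8(14)-ene-4,6,9-triol (both C9 epimers)
Conditions: i-PrMgCl (5 equiv), CeCl3 (5 equiv), THF, −78 → 0 °C; aqueous NH4Cl
Reagents that add atoms: isopropylmagnesium chloride CC(C)[Mg]Cl
Why: Organocerium addition to an enolisable ketone, in which the weakly basic reagent should attack C4 from the face anti to the vicinal C6 branch on C5 (the face of H-5), so the hydroxyl ends cis to CH3-15 and C4 is set as R.

Step 9
Reactants: 14 (1R,4R,5S,6S)-dauc-8(14)-ene-4,6,9-triol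
Product: 17 (1R,4R,5S,6S)-dauc-8-ene-4,6-diol (jaeschkeanadiol), via sulfonylhydrazine 15 (not isolated), via allylic diazene 16 (not isolated)
Conditions: 2-nitrobenzenesulfonylhydrazide, PPh3, DEAD, N-methylmorpholine, −30 → 23 °C
Reagents that add atoms: none
Why: Mitsunobu-type reductive 1,3-transposition of an allylic alcohol, in which the allylic C9 carbinol (the only activated and least hindered hydroxyl) is displaced by the sulfonylhydrazide, loss of sulfinate gives an allylic diazene, and retro-ene loss of N2 delivers hydrogen to C14 and moves the double bond to C8=C9, so both C9 epimers converge.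

Step 10
Reactants: 17 (1R,4R,5S,6S)-dauc-8-ene-4,6-diol
Product: 18 (1R,4R,5S,6S,8R,9S)-8,9-epoxydaucane-4,6-diol
Conditions: VO(acac)2 (5 mol %), t-BuOOH, CH2Cl2, 0 → 23 °C
Reagents that add atoms: tert-butyl hydroperoxide CC(C)(C)OO
Why: Vanadium-catalysed hydroxyl-directed epoxidation of a homoallylic alcohol, in which the C6 hydroxyl binds the metal peroxide and should deliver oxygen to the face of C8=C9 syn to itself, setting C8 (R) and C9 (S).

Step 11
Reactants: 18 (1R,4R,5S,6S,8R,9S)-8,9-epoxydaucane-4,6-diol
Product: 19 (1R,4R,5S,6S,8R,9S)-8,9-epoxy-4-hydroxydaucan-6-yl benzoate (CNP0340059.1)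
Conditions: (PhCO)2O, Et3N, DMAP (cat.), CH2Cl2, 23 °C
Reagents that add atoms: benzoic anhydride O=C(OC(=O)c1ccccc1)c1ccccc1
Why: DMAP-catalysed acylation should esterify only the secondary C6 hydroxyl, since the tertiary C4 hydroxyl is unreactive and the basic chloride-free conditions spare the oxirane.

**Compound list**

1 | 3-ethoxycyclopent-2-en-1-one | CCOC1=CC(=O)CC1 | starting material
2 | (1,3-dioxolan-2-ylmethyl)magnesium bromide | Br[Mg]CC1OCCO1 | starting material
3 | 1-(1,3-dioxolan-2-ylmethyl)-3-ethoxycyclopent-2-en-1-ol (racemic; present as its bromomagnesium alkoxide; not isolated) | CCOC1=CC(O)(CC2OCCO2)CC1 | intermediate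
4 | 3-(1,3-dioxolan-2-ylmethyl)cyclopent-2-en-1-one | O=C1C=C(CC2OCCO2)CC1 | intermediate
5 | dimethylaluminium enolate of (3R)-3-(1,3-dioxolan-2-ylmethyl)-3-methylcyclopentanone, double bond toward C5 (not isolated) | C[Al](C)OC1=C[C@@](C)(CC2OCCO2)CC1 | intermediate
6 | trimethyl{[(3R)-3-(1,3-dioxolan-2-ylmethyl)-3-methylcyclopent-1-en-1-yl]oxy}silane | C[Si](C)(C)OC1=C[C@@](C)(CC2OCCO2)CC1 | intermediate
7 | (3R)-2-bromo-3-(1,3-dioxolan-2-ylmethyl)-3-methylcyclopentan-1-one (C2 epimers) | O=C1CC[C@](C)(CC2OCCO2)C1Br | intermediate
8 | 2-[(1R)-2-bromo-1-methyl-3-oxocyclopentyl]acetaldehyde (C2 epimers) | O=C1CC[C@](C)(CC=O)C1Br | intermediate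
9 | but-3-yn-1-ol | OCCC#C | starting material
10 | 3-iodobut-3-en-1-ol | OCCC(I)=C | intermediate
11 | 3-iodobut-3-enal | O=CCC(I)=C | intermediate
12 | 2-[(1R,2S)-2-[(1S)-1-hydroxy-3-iodobut-3-en-1-yl]-1-methyl-3-oxocyclopentyl]acetaldehyde (anti aldol adduct; present as its chromium alkoxide; not isolated) | O=C1CC[C@](C)(CC=O)[C@H]1[C@@H](O)CC(I)=C | intermediate
13 | (1R,5S,6S)-6,9-dihydroxy-11,12,13-trinordauc-8(14)-en-4-one: trans-fused ring A cyclopentanone / ring B cycloheptane with 6α-OH, C8 exo-methylene, 9-OH (both epimers), 15-CH3 β, H-5 α | O=C1CC[C@]2(C)CC(O)C(=C)C[C@H](O)[C@H]21 | intermediate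
14 | (1R,4R,5S,6S)-dauc-8(14)-ene-4,6,9-triol (C9 epimers) | CC(C)[C@]1(O)CC[C@]2(C)CC(O)C(=C)C[C@H](O)[C@H]21 | intermediate
15 | N-(2-nitrobenzenesulfonyl)-N-alkylhydrazine formed at C9 of 14 (not isolated) | CC(C)[C@]1(O)CC[C@]2(C)CC(N(N)S(=O)(=O)c3ccccc3[N+](=O)[O-])C(=C)C[C@H](O)[C@H]21 | intermediate
16 | C9 allylic monoalkyl diazene (not isolated) | CC(C)[C@]1(O)CC[C@]2(C)CC(N=N)C(=C)C[C@H](O)[C@H]21 | intermediate
17 | (1R,4R,5S,6S)-dauc-8-ene-4,6-diol (jaeschkeanadiol) | CC(C)[C@]1(O)CC[C@]2(C)CC=C(C)C[C@H](O)[C@H]21 | intermediate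
18 | (1R,4R,5S,6S,8R,9S)-8,9-epoxydaucane-4,6-diol | CC(C)[C@]1(O)CC[C@]2(C)C[C@@H]3O[C@]3(C)C[C@H](O)[C@H]21 | intermediate
19 | (1R,4R,5S,6S,8R,9S)-8,9-epoxy-4-hydroxydaucan-6-yl benzoate (CNP0340059.1) | CC(C)[C@]1(O)CC[C@]2(C)C[C@@H]3O[C@]3(C)C[C@H](OC(=O)c3ccccc3)[C@H]21 | target

**Step count and risks**

Total step count: 11 (steps 5 and 6 prepare aldehyde 11).
Longest linear sequence: 9 steps (steps 1–4 and 7–11).

Steps most likely to fail:

1. Step 7. What may go wrong: self-addition between the bifunctional partners (the enolate from one molecule of 8 adding to the C9 aldehyde of another, or intermolecular alkenylchromium addition), isomerisation of 11 into conjugation, and insufficient facial selectivity at C5. Fallback: the two bonds are made stepwise on a substrate whose C9 aldehyde stays masked. It sets out from enol silane 6: MeLi (THF, 0 °C) liberates the lithium enolate, which is added at −78 °C to 11 to give the acetal-protected anti aldol adduct (2S,3R)-3-(1,3-dioxolan-2-ylmethyl)-2-[(1S)-1-hydroxy-3-iodobut-3-en-1-yl]-3-methylcyclopentan-1-one F1. No second aldehyde is present, and the bulky dioxolanylmethyl arm should shield one enolate face better. 1 M HCl/THF then unmasks the aldehyde to give 12 as an isolated compound, and a separate Nozaki–Hiyama–Kishi cyclisation (CrCl2, NiCl2 cat., DMF, high dilution) comes back to the route at 13.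

2. Step 9. What may go wrong: activation of the wrong carbinol (C6) or elimination and allylic displacement pathways during the Mitsunobu event. Fallback: the same allylic diazene is reached by oxidation and hydrazone reduction instead of a displacement. It sets out from triol 14: MnO2 (CH2Cl2) oxidises only the allylic C9 carbinol to the α-methylene ketone (1R,4R,5S,6S)-4,6-dihydroxydauc-8(14)-en-9-one F2. Condensation with 4-methylbenzenesulfonylhydrazide gives its tosylhydrazone F3, and catecholborane followed by NaOAc (reduction of the unsaturated tosylhydrazone with alkene transposition) comes back to the route at 17.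

3. Step 8. What may go wrong: retro-aldol cleavage or enolisation of the metal aldolate formed from the free β-hydroxy ketone, and incomplete facial selectivity. Fallback: the addition is run on a substrate without acidic hydroxyls. It sets out from 13: Et3SiOTf/2,6-lutidine gives the 6,9-bis(triethylsilyl) ether of 13 F4, i-PrMgCl/CeCl3 adds to C4 to give the 6,9-bis(triethylsilyl) ether of 14 F5, and Bu4NF (THF) comes back to the route at 14.

Further compounds
F1 | step 7 | (2S,3R)-3-(1,3-dioxolan-2-ylmethyl)-2-[(1S)-1-hydroxy-3-iodobut-3-en-1-yl]-3-methylcyclopentan-1-one | O=C1CC[C@](C)(CC2OCCO2)[C@H]1[C@@H](O)CC(I)=C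
F2 | step 9 | (1R,4R,5S,6S)-4,6-dihydroxydauc-8(14)-en-9-one | CC(C)[C@]1(O)CC[C@]2(C)CC(=O)C(=C)C[C@H](O)[C@H]21
F3 | step 9 | 4-methylbenzenesulfonylhydrazone of F2 | CC(C)[C@]1(O)CC[C@]2(C)CC(=NNS(=O)(=O)c3ccc(C)cc3)C(=C)C[C@H](O)[C@H]21
F4 | step 8 | 6,9-bis(triethylsilyl) ether of 13 | O=C1CC[C@]2(C)CC(O[Si](CC)(CC)CC)C(=C)C[C@H](O[Si](CC)(CC)CC)[C@H]21
F5 | step 8 | 6,9-bis(triethylsilyl) ether of 14 | CC(C)[C@]1(O)CC[C@]2(C)CC(O[Si](CC)(CC)CC)C(=C)C[C@H](O[Si](CC)(CC)CC)[C@H]21
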